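**Late readings.** At the last autumn reading, 2.50 d, starting material, target and isomer of the product together held 70.6 % of the charge. That is close to the 0.700 left if the protic impurity, a fraction 0.300 of the charge, removes starting material one for one. I therefore counted the product flow from that fraction.

| flask | starting material | partner | protic impurity | temperature | remark | time |
|---|---|---|---|---|---|---|
| autumn | 20 mM | 0.25 equiv | 6 mM | 66 °C | run made earlier |  |
| spring | 20 mM | 0.38 equiv | 6 mM | 80 °C | run made earlier |  |
| eta | 20 mM | 0.500 equiv | 6.00 mM | 60 °C |  | 4.0 d |
| gamma | 20 mM | 0.500 equiv | 6.00 mM | 85 °C |  | 4.0 d |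

autumn run (percent of the starting material charged)

| time / d | tight pair / % | isomer of the product / % | target / % | starting material / % |
|---|---|---|---|---|
| 0.208 | 0.2 | 0.1 | 0.4 | 69.9 |
| 0.417 | 0.1 | 0 | 0.7 | 68.5 |
| 1.04 | 0 | 1.0 | 1.8 | 68.0 |
| 2.50 | 0 | 2.2 | 2.9 | 65.5 |

spring run (percent of the starting material charged)

| time / h | tight pair / % | isomer of the product / % | target / % | starting material / % |
|---|---|---|---|---|
| 6.00 | 0.2 | 0.4 | 2.8 | 66.7 |
| 12.0 | 0 | 1.6 | 3.1 | 65.9 |
| 15.0 | 0 | 0.5 | 3.5 | 63.7 |
| 20.0 | 0 | 2.2 | 5.4 | 62.9 |

(each reading ± 0.5 percentage points)

- percent here means starting material units held: one homo dimer counts as two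
- steps thought possible: starting material <-> tight pair; tight pair <-> loose pair; partner + tight pair -> target; partner + loose pair -> isomer of the product; starting material + protic impurity -> quenched substrate; 2 starting material -> homo dimer

- which of these there is most of at the end, counted by the starting material in it, eta (isomer of the product / target / tight pair / starting material)
- which of these there is most of at the end, counted by the starting material in it, gamma (isomer of the product / target / tight pair / starting material)
- how much there is at the end of the one of these that leads, in percent of the starting material charged: eta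
- how much there is at the end of the one of these that leads, in percent of the starting material charged: gamma

**Start rate.** I took target and isomer as one flow, assumed first order in partner, and used the last readings. The autumn run gave 0.0204 d⁻¹ and the spring run 0.0912 d⁻¹. Per unit of partner charged, that is a factor 2.94 between 66 °C and 80 °C. Scaled exponentially in temperature, gamma starts at 0.176 d⁻¹.

**Slowing.** Each unit of product takes one starting material and one partner, and partner is the limiting reagent of these two. Unslowed, gamma would make 0.704 in 4.0 d, more than the 0.500 equiv of partner. So I used the pair constant 0.504 d⁻¹, the start rate divided by the two starting fractions; the rate at any moment is this constant times free starting material times free partner. Integrated, this reckoning gives gamma free partner 0.183 and product 0.317. In it, starting material slows the rate by a factor 0.383/0.700, which is 0.547, and partner by 0.366, so my end rate is 0.200 of my start rate. My gamma figure for starting material is 0.383. For eta, the constant scaled to 60 °C gives starting material at 0.613.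

**The forecast.** It named starting material for eta at 63 % and starting material for gamma at 36 %, “so starting material still leads”. Its eta figure lies above mine and its gamma figure below mine.

**The result.** Eta gave starting material at 61.2 %, and gamma gave starting material at 37.6 %, with target at 25.3 %. Gamma kept 38.1 % of its partner free. The pair constant with gamma's end amounts gives a product rate of 0.0361 d⁻¹. The forecast's choice for gamma would be wrong if target passed starting material, as target does in the flask at 110 °C below.

    starting material ⇌ tight pair (K = 3.89 × 10⁻⁴, k = 1.68 × 10⁻⁴ min⁻¹, Ea = 103 kJ mol⁻¹, ΔH = 15.0 kJ mol⁻¹)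
    tight pair ⇌ loose pair (K = 0.893, k = 0.247 min⁻¹, Ea = 88.0 kJ mol⁻¹, ΔH = −51.0 kJ mol⁻¹)
    partner + tight pair → target (k = 4.59 M⁻¹ min⁻¹, Ea = 68.0 kJ mol⁻¹)
    partner + loose pair → isomer of the product (k = 3.37 M⁻¹ min⁻¹, Ea = 77.0 kJ mol⁻¹)
    starting material + protic impurity → quenched substrate (k = 1.18 M⁻¹ min⁻¹, Ea = 68.0 kJ mol⁻¹)
    2 starting material → homo dimer (k = 3.15 × 10⁻⁵ M⁻¹ min⁻¹, Ea = 81.0 kJ mol⁻¹)
    (constants at 60 °C)

**Second flask.** In a flask like gamma but kept at 110 °C, the pair constant scales to 3.46 d⁻¹, which gives starting material at 0.209. The computed flask holds 18.9 % of it and 44.0 % of target, so target leads there.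

Readings and results come from a simulation on assumed constants, noise included.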